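**Strategy.** The three adjacent bromines at C4, C5 and C6 of the benzene ring are traced back to one nitrogen at C5. The C4–Br and C6–Br bonds are formed in one operation by an amino-directed double bromination, and C5–Br comes from the same amino group through its diazonium salt. The key step exploits that C5 is flanked by C4 and C6 while its para carbon C7a is a ring-fusion atom, and that the five-membered ring is still a lactam with sp3 C3, so no pyrrole position competes. Its precursor is plain 5-aminooxindole, a bicyclic lactam with a free NH2 at C5. Both sulfur groups are added afterwards, when no electrophilic bromine is left in play.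

Key step: step 1

Remark: the target is achiral, so no stereocentre has to be set; 1 is used as the commercial free base and 6 is drawn as its thione (thiolactam) tautomer.

Step 1
Reactants: 1 5-aminooxindole (5-amino-1,3-dihydro-2H-indol-2-one); 2 N-bromosuccinimide
Product: 3 5-amino-4,6-dibromo-1,3-dihydro-2H-indol-2-one
Conditions: 2 (2.0 equiv, in portions), DMF, −10 to 0 °C, dark
Reagents that add atoms: N-bromosuccinimide, O=C1CCC(=O)N1Br
Why: Each C–Br bond forms by electrophilic aromatic substitution: the ring attacks the polarised bromine of 2 to give a Wheland cation stabilised by the lone pair of the C5 amino group, and loss of a proton restores the arene. The closest known reaction type is the ortho,ortho-dibromination of para-substituted anilines with N-bromosuccinimide. No ring is closed and no stereocentre is created. The step needs site selectivity for C4 and C6 over C7 and over the C3 methylene: the free NH2 is a far stronger donor than the acylated N1, its para position C7a is blocked, and C7 lies meta to it. C3 can react only through the lactam enol or a radical chain, and both should be suppressed in a polar solvent at low temperature in the dark without acid, base or initiator. Charging exactly two equivalents of 2 in portions should stop the reaction at the dibromide and limit oxidation of the electron-rich aniline.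

Step 2
Reactants: 3 5-amino-4,6-dibromo-1,3-dihydro-2H-indol-2-one
Product: 5 4,5,6-tribromo-1,3-dihydro-2H-indol-2-one, via diazonium bromide 4 (not isolated)
Conditions: NaNO2 (1.0 equiv), 48% aq HBr, AcOH, 0–5 °C; then CuBr, 48% aq HBr, 60 °C
Reagents that add atoms: hydrobromic acid, Br; CuBr, [Cu]Br; NaNO2, [Na+].[O-]N=O (nitrogen carried only by 4 and lost as N2)
Why: Diazotisation of the primary arylamine followed by the Sandmeyer reaction, in which CuBr reduces the diazonium ion to an aryl radical that takes bromine from the CuBr2 so formed, is the standard replacement of NH2 by Br on 2,6-dibromoanilines, and fast N-nitrosation with a single equivalent of nitrite at 0 °C should outrun nitrosation of the slowly enolising C3 methylene.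

Step 3
Reactants: 5 4,5,6-tribromo-1,3-dihydro-2H-indol-2-one
Product: 6 4,5,6-tribromo-1,3-dihydro-2H-indole-2-thione
Conditions: P4S10, NaHCO3, THF, rt, argon
Reagents that add atoms: P4S10, S=P12SP3(=S)SP(=S)(S1)SP(=S)(S2)S3
Why: Thionation of a secondary lactam with P4S10 activated by NaHCO3 is a mild, established carbonyl-to-thiocarbonyl exchange for oxindoles that leaves aryl bromides untouched, and the air-sensitive thione is kept under argon and used at once so that oxidative disulfide formation is avoided.

Step 4
Reactants: 6 4,5,6-tribromo-1,3-dihydro-2H-indole-2-thione; 7 iodomethane
Product: 8 4,5,6-tribromo-2-(methylsulfanyl)-1H-indole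
Conditions: 7 (1.05 equiv), K2CO3, acetone, 0 °C to rt, argon
Reagents that add atoms: iodomethane, CI
Why: Deprotonation gives the ambident indole-2-thiolate, whose soft sulfur undergoes SN2 S-methylation with iodomethane, and the thioimidate so formed is the aromatic 1H-indole, so alkylation and aromatisation occur together while the near-stoichiometric charge of 7 spares the indole nitrogen.

Step 5
Reactants: 8 4,5,6-tribromo-2-(methylsulfanyl)-1H-indole; 9 dimethyl disulfide
Product: 11 4,5,6-tribromo-2,3-bis(methylsulfanyl)-1H-indole, via methanesulfenyl chloride 10 (not isolated)
Conditions: 9, SO2Cl2, CH2Cl2, −20 °C; then 8, CH2Cl2/THF, −40 to 0 °C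
Reagents that add atoms: dimethyl disulfide, CSSC; sulfuryl chloride, O=S(=O)(Cl)Cl (chlorine carried only by 10)
Why: Electrophilic sulfenylation of an indole at C3, an electrophilic aromatic substitution at the only free and most nucleophilic pyrrole carbon, which the C2 sulfur activates further, with a sulfenyl chloride freshly made by chlorinolysis of the disulfide is a standard way to 3-(alkylsulfanyl)indoles.

**Compound list**

1 | 5-aminooxindole (5-amino-1,3-dihydro-2H-indol-2-one) | Nc1ccc2NC(=O)Cc2c1 | starting material
2 | N-bromosuccinimide (1-bromopyrrolidine-2,5-dione) | O=C1CCC(=O)N1Br | starting material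
3 | 5-amino-4,6-dibromo-1,3-dihydro-2H-indol-2-one | Nc1c(Br)cc2NC(=O)Cc2c1Br | intermediate
4 | 4,6-dibromo-2-oxo-2,3-dihydro-1H-indole-5-diazonium bromide | N#[N+]c1c(Br)cc2NC(=O)Cc2c1Br.[Br-] | intermediate
5 | 4,5,6-tribromo-1,3-dihydro-2H-indol-2-one | O=C1Cc2c(N1)cc(Br)c(Br)c2Br | intermediate
6 | 4,5,6-tribromo-1,3-dihydro-2H-indole-2-thione | S=C1Cc2c(N1)cc(Br)c(Br)c2Br | intermediate
7 | iodomethane | CI | starting material
8 | 4,5,6-tribromo-2-(methylsulfanyl)-1H-indole | CSc1cc2c([nH]1)cc(Br)c(Br)c2Br | intermediate
9 | dimethyl disulfide | CSSC | starting material
10 | methanesulfenyl chloride | CSCl | intermediate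
11 | 4,5,6-tribromo-2,3-bis(methylsulfanyl)-1H-indole | CSc1[nH]c2cc(Br)c(Br)c(Br)c2c1SC | target

Total step count: 5
Longest linear sequence: 5 steps (1 → 3 → 5 → 6 → 8 → 11)

**Steps most likely to fail**

First, step 1 (the key step). What may go wrong is oxidation of the electron-rich aminolactam by the N-bromo reagent, a third substitution at C7 or enol bromination at C3 while both equivalents are present, or stalling before the more hindered C4 reacts. The fallback sets out from 1 and comes back at 3, and it replaces the single double substitution by two separate single substitutions with an isolated monobromide. Compound 1 is treated with one equivalent of tetrabutylammonium tribromide in CH2Cl2/MeOH at 0 °C, which should give 5-amino-6-bromo-1,3-dihydro-2H-indol-2-one F1, possibly accompanied by 5-amino-4-bromo-1,3-dihydro-2H-indol-2-one F2. Both are less electron-rich than 1 and both keep one free position ortho to the amino group. After removal of unreacted 1 and the ammonium salts, the monobromide material is therefore brominated with one equivalent of Br2 in AcOH buffered with NaOAc at room temperature and should converge on 3.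

Second, step 2. What may go wrong is nitrosation of the C3 methylene through the lactam enol while the weakly basic, poorly soluble and hindered amine diazotises slowly, and hydrolysis of the diazonium ion to a phenol in hot aqueous acid. The fallback sets out from 3 and comes back at 5, and it separates diazotisation from halogen delivery under water-free conditions. Compound 3 is treated with one equivalent of NOBF4 in MeCN at −30 °C and the salt is precipitated with Et2O, which should give 4,6-dibromo-2-oxo-2,3-dihydro-1H-indole-5-diazonium tetrafluoroborate F3 as an isolable solid. Stirring F3 with LiBr and a catalytic amount of CuBr in dry MeCN at room temperature should then deliver 5 by the same radical bromine transfer, without nitrous acid or water present.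

Third, step 5. What may go wrong is transfer of electrophilic chlorine instead of sulfur to C3, oxidation at the C2 sulfur by residual chlorinating agent, slow attack at a C3 that is flanked by the C4 bromine and deactivated by three halogens, and acid-promoted scrambling of the methylsulfanyl groups by the hydrogen chloride released. The fallback sets out from 8 and comes back at 11, and it brings in the C3 sulfur as a sulfonium group that is then dealkylated. Dimethyl sulfide and N-chlorosuccinimide in CH2Cl2 at −20 °C should form S,S-dimethyl-N-succinimidosulfonium chloride F4 (the Corey–Kim reagent), which contains no free sulfenyl chloride. Addition of 8 at −20 °C to room temperature should give dimethyl[4,5,6-tribromo-2-(methylsulfanyl)-1H-indol-3-yl]sulfonium chloride F5, collected by filtration. Heating F5 in DMF at about 100 °C should let chloride remove one S-methyl group by SN2 attack and leave 11.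

**Further compounds**

F1 | step 1 | 5-amino-6-bromo-1,3-dihydro-2H-indol-2-one | Nc1cc2CC(=O)Nc2cc1Br
F2 | step 1 | 5-amino-4-bromo-1,3-dihydro-2H-indol-2-one | Nc1ccc2NC(=O)Cc2c1Br
F3 | step 2 | 4,6-dibromo-2-oxo-2,3-dihydro-1H-indole-5-diazonium tetrafluoroborate | N#[N+]c1c(Br)cc2NC(=O)Cc2c1Br.F[B-](F)(F)F
F4 | step 5 | S,S-dimethyl-N-succinimidosulfonium chloride | C[S+](C)N1C(=O)CCC1=O.[Cl-]
F5 | step 5 | dimethyl[4,5,6-tribromo-2-(methylsulfanyl)-1H-indol-3-yl]sulfonium chloride | CSc1[nH]c2cc(Br)c(Br)c(Br)c2c1[S+](C)C.[Cl-]
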